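The route rests on cutting the 1,2-dioxolane ring at C3–C4 and O1–C5. C3, with its methyl and acetate arm, is at the oxidation level of methyl acetoacetate and becomes a silylperoxycarbenium ion that already holds O2–O1. C4–C5 is the terminal 2-methylalk-1-ene of the complete side chain, made from (R)-citronellic acid by Julia–Kocienski olefination. The key step is a chiral-anion-controlled formal [3+2] annulation: the racemic silylperoxy ketal ionises to a planar cation, so both enantiomers converge, and the C–C bond, the O–C bond and both quaternary centres arise in one operation. Saponification ends the synthesis.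

Key step: step 11

Assumption: the sense of induction of the chiral acid in step 11 cannot be predicted from a model; the antipode that gives the (3S,5R) ring is chosen after a trial run, both antipodes being accessible from (R)- or (S)-BINOL.

Step 1
Reactants: 1 1-phenylprop-2-en-1-ol (racemic); 2 triethyl orthoacetate
Product: 4 ethyl (4E)-5-phenylpent-4-enoate, via ketene acetal 3 (not isolated)
Conditions: 2 (excess), propionic acid (cat.), neat, 140 °C, EtOH distilled off
Reagents that add atoms: none
Why: Johnson–Claisen rearrangement, in which acid-catalysed exchange gives 3 and its chair [3,3] shift with phenyl equatorial should deliver the E-styrene together with the two-carbon ester arm.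

Step 2
Reactants: 4 ethyl (4E)-5-phenylpent-4-enoate
Product: 5 (4E)-5-phenylpent-4-en-1-ol
Conditions: LiAlH4, Et2O, 0 °C; H2O/NaOH work-up
Reagents that add atoms: none
Why: Hydride reduction of the ester to the primary alcohol, to which the styrene is inert.

Step 3
Reactants: 5 (4E)-5-phenylpent-4-en-1-ol
Product: 6 1-phenyl-5-{[(4E)-5-phenylpent-4-en-1-yl]sulfanyl}-1H-tetrazole
Conditions: 1-phenyl-1H-tetrazole-5-thiol, PPh3, DIAD, THF, 0 °C → rt
Reagents that add atoms: 1-phenyl-1H-tetrazole-5-thiol, Sc1nnnn1-c1ccccc1
Why: Mitsunobu thioetherification, in which the acidic thiol displaces the activated primary alcohol by SN2 with no stereocentre involved.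

Step 4
Reactants: 6 1-phenyl-5-{[(4E)-5-phenylpent-4-en-1-yl]sulfanyl}-1H-tetrazole
Product: 7 1-phenyl-5-{[(4E)-5-phenylpent-4-en-1-yl]sulfonyl}-1H-tetrazole
Conditions: 30% H2O2, (NH4)6Mo7O24·4H2O (cat.), EtOH, 0 °C → rt
Reagents that add atoms: hydrogen peroxide, OO
Why: Molybdate-catalysed sulfide-to-sulfone oxidation, which is selective for sulfur over the conjugated alkene.

Step 5
Reactants: 8 (R)-citronellic acid [(3R)-3,7-dimethyloct-6-enoic acid]
Product: 10 (4R)-4,8-dimethylnon-7-en-2-one, via dilithium gem-diolate 9 (not isolated)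
Conditions: MeLi (2.2 equiv), Et2O, 0 °C → rt; inverse quench into cold 1 M HCl
Reagents that add atoms: methyllithium, [Li]C
Why: Addition of methyllithium to the lithium carboxylate gives 9, which does not collapse before the quench, so the methyl ketone should form without over-addition and with the β-stereocentre untouched.

Step 6
Reactants: 10 (4R)-4,8-dimethylnon-7-en-2-one
Product: 12 (4R)-4-methyl-6-oxoheptanal, via ozonide 11 (not isolated)
Conditions: O3, CH2Cl2, −78 °C; then PPh3, −78 °C → rt
Reagents that add atoms: ozone, [O-][O+]=O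
Why: Ozonolysis (Criegee mechanism) of the only alkene and reductive cleavage of 11 by PPh3 should give the aldehyde, the ketone being inert and C4 not epimerisable.

Step 7
Reactants: 12 (4R)-4-methyl-6-oxoheptanal; 7 1-phenyl-5-{[(4E)-5-phenylpent-4-en-1-yl]sulfonyl}-1H-tetrazole
Product: 14 (4R,7E,11E)-4-methyl-12-phenyldodeca-7,11-dien-2-one, via potassium sulfonyl carbanion 13 (not isolated)
Conditions: 7, KN(SiMe3)2, DME, −60 °C, 30 min; then 12, −60 °C → rt; sat. NH4Cl
Reagents that add atoms: none
Why: Julia–Kocienski olefination, in which pre-formed 13 should add to the aldehyde far faster than it adds to or enolises the methyl ketone, and the 1-phenyltetrazolyl sulfone with a potassium base in DME is the combination known to favour the E-alkene.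

Step 8
Reactants: 14 (4R,7E,11E)-4-methyl-12-phenyldodeca-7,11-dien-2-one
Product: 15 (4R,7E,11E)-2,4-dimethyl-12-phenyldodeca-1,7,11-triene
Conditions: Ph3PCH3Br, KOtBu, THF, 0 °C → rt
Reagents that add atoms: methyltriphenylphosphonium bromide, C[P+](c1ccccc1)(c1ccccc1)c1ccccc1.[Br-]
Why: Wittig methylenation of the methyl ketone with the non-stabilised ylide, which touches neither the stereocentre nor the two E-alkenes.

Step 9
Reactants: 16 methyl 3-methylbut-3-enoate
Product: 18 methyl 3-hydroperoxy-3-methoxybutanoate (racemic), via carbonyl oxide 17 (not isolated)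
Conditions: O3, CH2Cl2/MeOH (4:1), −78 °C; N2 purge; concentrated cold and used at once
Reagents that add atoms: ozone, [O-][O+]=O; methanol, CO
Why: Ozonolysis in methanol, in which cycloreversion of the primary ozonide should place 17 on the disubstituted carbon with loss of formaldehyde and methanol traps it as the α-methoxy hydroperoxide (Criegee trapping), the racemic ketal centre being intended.

Step 10
Reactants: 18 methyl 3-hydroperoxy-3-methoxybutanoate
Product: 19 methyl 3-methoxy-3-[(triethylsilyl)peroxy]butanoate (racemic)
Conditions: Et3SiCl, imidazole, DMF, 0 °C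
Reagents that add atoms: chlorotriethylsilane, CC[Si](Cl)(CC)CC
Why: O-silylation of the hydroperoxide under mild base gives the triethylsilyl peroxyketal, the established precursor type of silylperoxycarbenium ions.

Step 11
Reactants: 15 (4R,7E,11E)-2,4-dimethyl-12-phenyldodeca-1,7,11-triene; 19 methyl 3-methoxy-3-[(triethylsilyl)peroxy]butanoate
Product: 22 methyl 2-[(3S,5R)-3,5-dimethyl-5-[(2R,5E,9E)-2-methyl-10-phenyldeca-5,9-dien-1-yl]-1,2-dioxolan-3-yl]acetate, via silylperoxycarbenium ion 20 (not isolated), via tertiary carbocation 21 (not isolated)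
Conditions: confined chiral imidodiphosphorimidate Brønsted acid (BINOL-derived, N-triflyl core, 3,3′-aryl wings; 5 mol %), 4 Å molecular sieves, toluene, −78 → −40 °C, 19 (1.3 equiv) added slowly
Reagents that add atoms: none
Why: Proposed new method: the confined chiral acid ionises racemic 19 at its methoxy group (by protonation in the first turnover, afterwards as its triethylsilyl form), so both ketal enantiomers converge on the planar ion 20 paired with the chiral imidodiphosphorimidate anion; the CH2 terminus of the 2-methylalk-1-ene of 15 attacks C3 of 20 (C4–C3 bond) to give 21, whose C5 is captured by the silylated peroxide oxygen (O1–C5 bond), and the released Et3Si+ returns to the anion and carries the chain (net by-product Et3SiOMe). The closest known reactions are the SnCl4-mediated annulation of triethylsilyl peroxyketals with alkenes, which is racemic, and silylium imidodiphosphorimidate catalysis of additions to ketone-derived oxocarbenium ions, including the asymmetric intermolecular Prins reaction. The dioxolane closes in a stepwise polar [3+2] mode, the ring-forming event being five-membered collapse of an oxygen nucleophile onto the tertiary C5 cation. C3 (S) is set in the C–C bond formation by the chiral anion, which has to tell the methyl from the CH2CO2Me arm of 20 as this catalyst class does for methyl alkyl ketones; C5 (R) is set in the ring closure inside the same ion pair, where the branched C6 arm should lie trans to the ester arm both for the fit in the catalyst pocket and for the lower strain of that envelope. The C7 centre of 15 is a remote spectator, so the step needs full catalyst control of two quaternary centres and site selection among three alkenes; the latter is secured because only the 1,1-disubstituted alkene gives a tertiary cation held next to the peroxide oxygen, the 1,2-disubstituted alkene and the β-alkylstyrene being far less nucleophilic toward carbenium ions.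

Step 12
Reactants: 22 methyl 2-[(3S,5R)-3,5-dimethyl-5-[(2R,5E,9E)-2-methyl-10-phenyldeca-5,9-dien-1-yl]-1,2-dioxolan-3-yl]acetate
Product: 23 2-[(3S,5R)-3,5-dimethyl-5-[(2R,5E,9E)-2-methyl-10-phenyldeca-5,9-dien-1-yl]-1,2-dioxolan-3-yl]acetic acid
Conditions: LiOH·H2O, THF/MeOH/H2O, 0 °C → rt; then cold 1 M HCl to pH 3
Reagents that add atoms: lithium hydroxide, [Li+].[OH-]; water, O
Why: Saponification (BAc2) at low temperature; both ring carbons are quaternary, so no Kornblum–DeLaMare fragmentation is possible, and the dialkyl peroxide and the alkenes should tolerate aqueous LiOH.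

Compound list
1 | 1-phenylprop-2-en-1-ol (racemic) | C=CC(O)c1ccccc1 | starting material
2 | triethyl orthoacetate | CCOC(C)(OCC)OCC | starting material
3 | 1-ethoxy-1-[(1-phenylprop-2-en-1-yl)oxy]ethene (ketene acetal) | C=C(OCC)OC(C=C)c1ccccc1 | intermediate
4 | ethyl (4E)-5-phenylpent-4-enoate | CCOC(=O)CC/C=C/c1ccccc1 | intermediate
5 | (4E)-5-phenylpent-4-en-1-ol | OCCC/C=C/c1ccccc1 | intermediate
6 | 1-phenyl-5-{[(4E)-5-phenylpent-4-en-1-yl]sulfanyl}-1H-tetrazole | c1ccc(cc1)/C=C/CCCSc1nnnn1-c1ccccc1 | intermediate
7 | 1-phenyl-5-{[(4E)-5-phenylpent-4-en-1-yl]sulfonyl}-1H-tetrazole | O=S(=O)(CCC/C=C/c1ccccc1)c1nnnn1-c1ccccc1 | intermediate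
8 | (R)-citronellic acid, (3R)-3,7-dimethyloct-6-enoic acid | C[C@H](CCC=C(C)C)CC(=O)O | starting material
9 | dilithium (4R)-4,8-dimethylnon-7-ene-2,2-diolate | C[C@H](CCC=C(C)C)CC(C)([O-])[O-].[Li+].[Li+] | intermediate
10 | (4R)-4,8-dimethylnon-7-en-2-one | C[C@H](CCC=C(C)C)CC(C)=O | intermediate
11 | (4R)-6-(5,5-dimethyl-1,2,4-trioxolan-3-yl)-4-methylhexan-2-one (ozonide, epimers at the ring CH) | C[C@H](CCC1OOC(C)(C)O1)CC(C)=O | intermediate
12 | (4R)-4-methyl-6-oxoheptanal | C[C@H](CCC=O)CC(C)=O | intermediate
13 | potassium α-sulfonyl carbanion of 7 | [K+].O=S(=O)([CH-]CC/C=C/c1ccccc1)c1nnnn1-c1ccccc1 | intermediate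
14 | (4R,7E,11E)-4-methyl-12-phenyldodeca-7,11-dien-2-one | C[C@H](CC/C=C/CC/C=C/c1ccccc1)CC(C)=O | intermediate
15 | (4R,7E,11E)-2,4-dimethyl-12-phenyldodeca-1,7,11-triene | C[C@H](CC/C=C/CC/C=C/c1ccccc1)CC(C)=C | intermediate
16 | methyl 3-methylbut-3-enoate | COC(=O)CC(C)=C | starting material
17 | carbonyl oxide of methyl acetoacetate | COC(=O)CC(C)=[O+][O-] | intermediate
18 | methyl 3-hydroperoxy-3-methoxybutanoate (racemic) | COC(=O)CC(C)(OC)OO | intermediate
19 | methyl 3-methoxy-3-[(triethylsilyl)peroxy]butanoate (racemic) | COC(=O)CC(C)(OC)OO[Si](CC)(CC)CC | intermediate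
20 | O-triethylsilyl peroxycarbenium ion of methyl acetoacetate (ion pair with the chiral anion) | COC(=O)CC(C)=[O+]O[Si](CC)(CC)CC | intermediate
21 | C5 cation of methyl (3S,7R,10E,14E)-3,5,7-trimethyl-15-phenyl-3-[(triethylsilyl)peroxy]pentadeca-10,14-dienoate | C[C@H](CC/C=C/CC/C=C/c1ccccc1)C[C+](C)C[C@@](C)(CC(=O)OC)OO[Si](CC)(CC)CC | intermediate
22 | methyl 2-[(3S,5R)-3,5-dimethyl-5-[(2R,5E,9E)-2-methyl-10-phenyldeca-5,9-dien-1-yl]-1,2-dioxolan-3-yl]acetate | C[C@H](CC/C=C/CC/C=C/c1ccccc1)C[C@]1(C)C[C@@](C)(CC(=O)OC)OO1 | intermediate
23 | 2-[(3S,5R)-3,5-dimethyl-5-[(2R,5E,9E)-2-methyl-10-phenyldeca-5,9-dien-1-yl]-1,2-dioxolan-3-yl]acetic acid | C[C@H](CC/C=C/CC/C=C/c1ccccc1)C[C@]1(C)C[C@@](C)(CC(=O)O)OO1 | target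

Total step count: 12. Longest linear sequence: 8 steps (steps 1, 2, 3, 4, 7, 8, 11, 12).

Steps most likely to fail

Step 11. The chiral anion may discriminate the two faces of the cation at C3, or the two modes of ring closure at C5, only partly, so that ring diastereomers form. The cation may also be diverted to the styrene or captured reversibly by the ester carbonyl. The fallback uses known chemistry, sets out from 14 and comes back at 22.
- Mukaiyama aldol addition of 2-(trimethylsilyloxy)propene to 14 (TiCl4, CH2Cl2, −78 °C) would give the tertiary aldol (6R,9E,13E)-4-hydroxy-4,6-dimethyl-14-phenyltetradeca-9,13-dien-2-one F1.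
- Acid-catalysed perhydrolysis of the tertiary carbinol (50% H2O2, cat. H2SO4, MeCN, 0 °C), with closure of the hydroperoxy ketone, would give the peroxy hemiketal 3,5-dimethyl-5-[(2R,5E,9E)-2-methyl-10-phenyldeca-5,9-dien-1-yl]-1,2-dioxolan-3-ol F2.
- MeOH with cat. TsOH would give 3-methoxy-3,5-dimethyl-5-[(2R,5E,9E)-2-methyl-10-phenyldeca-5,9-dien-1-yl]-1,2-dioxolane F3.
- TiCl4-mediated displacement of the methoxy group of F3 by 1-methoxy-1-(trimethylsilyloxy)ethene, through the cyclic peroxycarbenium ion, should bring in the acetate arm mainly anti to the branched C5 arm and so return to 22.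
- This sequence gives no facial control at C5, so 22 would have to be separated from its C5-epimeric series by preparative HPLC.

Step 7. The basic carbanion may enolise the keto aldehyde and start an intramolecular aldol closure, or the E selectivity of the new alkene may erode. The fallback sets out from 10 and comes back at 15.
- Wittig methylenation of 10 (Ph3PCH3Br, KOtBu) would give (4R)-2,4,8-trimethylnona-1,7-diene F4.
- Epoxidation with one equivalent of mCPBA at −20 °C, which should prefer the more electron-rich trisubstituted alkene, would give 3-[(3R)-3,5-dimethylhex-5-en-1-yl]-2,2-dimethyloxirane F5.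
- Cleavage with H5IO6 would give (4R)-4,6-dimethylhept-6-enal F6.
- Julia–Kocienski olefination of F6 with 13 then meets no ketone and leads directly to 15.

Step 9. The primary ozonide may fragment in the other sense (formaldehyde oxide plus methyl acetoacetate), or the β-ester hydroperoxide may cyclise to a peroxylactone during isolation. The fallback leaves 16 aside, sets out from purchased methyl acetoacetate and comes back at 18.
- Ketalisation with trimethyl orthoformate in MeOH (cat. TsOH) would give methyl 3,3-dimethoxybutanoate F7.
- Acid-catalysed exchange of one methoxy group for hydroperoxide (one equivalent of ethereal H2O2, cat. pyridinium p-toluenesulfonate, 0 °C) would give 18 without any ozonide fragmentation step.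

Further compounds
F1 | step 11 | (6R,9E,13E)-4-hydroxy-4,6-dimethyl-14-phenyltetradeca-9,13-dien-2-one (both C4 epimers) | C[C@H](CC/C=C/CC/C=C/c1ccccc1)CC(C)(O)CC(C)=O
F2 | step 11 | 3,5-dimethyl-5-[(2R,5E,9E)-2-methyl-10-phenyldeca-5,9-dien-1-yl]-1,2-dioxolan-3-ol (ring diastereomers) | C[C@H](CC/C=C/CC/C=C/c1ccccc1)CC1(C)CC(C)(O)OO1
F3 | step 11 | 3-methoxy-3,5-dimethyl-5-[(2R,5E,9E)-2-methyl-10-phenyldeca-5,9-dien-1-yl]-1,2-dioxolane (ring diastereomers) | C[C@H](CC/C=C/CC/C=C/c1ccccc1)CC1(C)CC(C)(OC)OO1
F4 | step 7 | (4R)-2,4,8-trimethylnona-1,7-diene | C[C@H](CCC=C(C)C)CC(C)=C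
F5 | step 7 | 3-[(3R)-3,5-dimethylhex-5-en-1-yl]-2,2-dimethyloxirane (epimers at the oxirane CH) | C[C@H](CCC1OC1(C)C)CC(C)=C
F6 | step 7 | (4R)-4,6-dimethylhept-6-enal | C[C@H](CCC=O)CC(C)=C
F7 | step 9 | methyl 3,3-dimethoxybutanoate | COC(=O)CC(C)(OC)OC
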